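The route builds ring B de novo instead of forming its crowded aryl–oxygen bonds. Ring B carries oxygen at C1 (to ring A), C3, C4 (to ring C) and C5 and hydrogen at C2 and C6; exactly this array results when the ethynyl ether of the ring A phenol is inserted between C=O and CH of a 3-benzyloxy-4-aryloxycyclobutenone whose aryloxy group is ring C. One thermal operation thus joins a ring A fragment and a ring C fragment and creates ring B with both ether oxygens in place. Rings D to K are then added as ready-made two-ring aryl iodides by copper-catalysed O-arylation, and 28 benzyl ethers are removed at the end.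

Key step: step 12

Remark: 1,3,5-tris(benzyloxy)benzene, 1,3-bis(benzyloxy)benzene and 2,3,4-trihydroxybenzaldehyde are taken as purchasable; cyclobutenone 26 is racemic and its single stereocentre vanishes on aromatisation, the target being achiral.

Step 1
Reactants: 1 1,3,5-tris(benzyloxy)benzene
Product: 4 2,4,6-tris(benzyloxy)phenol, via aryllithium 2 (not isolated), via dimethyl arylboronate 3 (not isolated)
Conditions: n-BuLi, THF, 0 °C to rt; B(OMe)3, −78 °C to rt; AcOH, 30% H2O2, 0 °C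
Reagents that add atoms: hydrogen peroxide OO
Why: Directed ortho-metalation at a carbon flanked by two benzyloxy groups, trapping as the boronate and peroxide oxidation of the C–B bond should place the fourth oxygen of ring A, all three ring CH positions being equivalent.

Step 2
Reactants: 4 2,4,6-tris(benzyloxy)phenol
Product: 5 1,3,5-tris(benzyloxy)-2-{[(E)-1,2-dichloroethenyl]oxy}benzene
Conditions: trichloroethylene, K2CO3, DMF, 70 °C
Reagents that add atoms: trichloroethylene ClC=C(Cl)Cl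
Why: Carbonate converts trichloroethylene into dichloroacetylene in the flask and the phenoxide adds to it in anti fashion (nucleophilic addition to a haloalkyne), which should give the E-configured dichlorovinyl ether.

Step 3
Reactants: 5 1,3,5-tris(benzyloxy)-2-{[(E)-1,2-dichloroethenyl]oxy}benzene
Product: 8 1,3,5-tris(benzyloxy)-2-(ethynyloxy)benzene, via chloroalkyne 6 (not isolated), via lithium acetylide 7 (not isolated)
Conditions: n-BuLi (2.5 equiv), THF, −78 to −40 °C; then H2O, −78 to 0 °C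
Reagents that add atoms: none
Why: Dehydrochlorination to chloroalkyne 6, chlorine–lithium exchange to acetylide 7 and protonation (the dichlorovinyl ether route to ynol ethers) should give the terminal ynol ether, both ortho positions of ring A being blocked against ring lithiation.

Step 4
Reactants: 9 benzyl alcohol
Product: 10 benzyl (E)-1,2-dichloroethenyl ether
Conditions: KH, THF, 0 °C; trichloroethylene, −50 °C to rt
Reagents that add atoms: trichloroethylene ClC=C(Cl)Cl
Why: The potassium alkoxide adds to dichloroacetylene formed in the flask from trichloroethylene (nucleophilic addition to a haloalkyne), which should give the E-dichlorovinyl ether.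

Step 5
Reactants: 10 benzyl (E)-1,2-dichloroethenyl ether
Product: 13 benzyl ethynyl ether, via chloroalkyne 11 (not isolated), via lithium acetylide 12 (not isolated)
Conditions: n-BuLi (2.2 equiv), Et2O, −78 °C; then H2O, −78 to 0 °C; kept as a cold ethereal solution
Reagents that add atoms: none
Why: The same elimination and chlorine–lithium exchange sequence should give the ynol ether, which is kept cold and used at once because benzyl alkynyl ethers undergo [3,3] sigmatropic rearrangement on warming.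

Step 6
Reactants: 14 2,3,4-trihydroxybenzaldehyde
Product: 15 2,3,4-tris(benzyloxy)benzaldehyde
Conditions: BnBr, K2CO3, DMF, 60 °C
Reagents that add atoms: benzyl bromide BrCc1ccccc1
Why: Williamson etherification of all three phenols should proceed fully, the chelated ortho hydroxyl reacting last on warming.

Step 7
Reactants: 15 2,3,4-tris(benzyloxy)benzaldehyde
Product: 17 2,3,4-tris(benzyloxy)phenol, via aryl formate 16 (not isolated)
Conditions: mCPBA, CH2Cl2, 0 °C to rt; then K2CO3 (cat.), MeOH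
Reagents that add atoms: mCPBA OOC(=O)c1cccc(Cl)c1
Why: Baeyer–Villiger oxidation of the electron-rich aldehyde with aryl migration (Dakin-type) gives formate 16, which methanolysis should convert into the phenol.

Step 8
Reactants: 17 2,3,4-tris(benzyloxy)phenol
Product: 18 1,2,3-tris(benzyloxy)-4-(methoxymethoxy)benzene
Conditions: MOMCl, i-Pr2NEt, CH2Cl2, 0 °C to rt
Reagents that add atoms: chloromethyl methyl ether COCCl
Why: O-Alkylation of the phenol with chloromethyl methyl ether should install the MOM group that later directs lithiation and masks the oxygen linking ring C to ring D.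

Step 9
Reactants: 18 1,2,3-tris(benzyloxy)-4-(methoxymethoxy)benzene
Product: 21 3,4,5-tris(benzyloxy)-2-(methoxymethoxy)phenol, via aryllithium 19 (not isolated), via dimethyl arylboronate 20 (not isolated)
Conditions: n-BuLi, THF, −20 to 0 °C; B(OMe)3, −78 °C to rt; AcOH, 30% H2O2, 0 °C
Reagents that add atoms: hydrogen peroxide OO
Why: MOM-directed ortho-lithiation at the only CH next to the acetal oxygen, borylation and oxidation (directed ortho-metalation) should introduce the fifth oxygen of ring C as a free phenol.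

Step 10
Reactants: 21 3,4,5-tris(benzyloxy)-2-(methoxymethoxy)phenol
Product: 23 2-[3,4,5-tris(benzyloxy)-2-(methoxymethoxy)phenoxy]acetic acid, via methyl ester 22 (not isolated)
Conditions: methyl bromoacetate, K2CO3, DMF, rt; then LiOH, THF/H2O; 1 M HCl to pH 4, 0 °C
Reagents that add atoms: methyl bromoacetate COC(=O)CBr; lithium hydroxide [Li+].[OH-]
Why: Williamson etherification followed by saponification in the same flask should give the aryloxyacetic acid, the mild cold acidification sparing the MOM ether.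

Step 11
Reactants: 23 2-[3,4,5-tris(benzyloxy)-2-(methoxymethoxy)phenoxy]acetic acid; 13 benzyl ethynyl ether
Product: 26 3-(benzyloxy)-4-[3,4,5-tris(benzyloxy)-2-(methoxymethoxy)phenoxy]cyclobut-2-en-1-one (racemic), via acid chloride 24 (not isolated), via aryloxyketene 25 (not isolated)
Conditions: 1-chloro-N,N,2-trimethylprop-1-en-1-amine, CH2Cl2, 0 °C to rt; then 13 (excess), NEt3 added slowly, CH2Cl2/Et2O, 0 °C to rt
Reagents that add atoms: none
Why: The chloroenamine should form acid chloride 24 without liberating HCl so that the MOM ether survives, NEt3 then gives aryloxyketene 25, and its thermal ketene–ynol ether [2+2] cycloaddition (terminal alkyne carbon to ketene carbonyl carbon) should deliver the 3-alkoxy-4-aryloxycyclobutenone as a racemate.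

Step 12
Reactants: 26 3-(benzyloxy)-4-[3,4,5-tris(benzyloxy)-2-(methoxymethoxy)phenoxy]cyclobut-2-en-1-one (racemic); 8 1,3,5-tris(benzyloxy)-2-(ethynyloxy)benzene
Product: 31 3-(benzyloxy)-5-[2,4,6-tris(benzyloxy)phenoxy]-2-[3,4,5-tris(benzyloxy)-2-(methoxymethoxy)phenoxy]phenol, via vinylketene 27 (not isolated), via vinylcyclobutenone 28 (not isolated), via dienylketene 29 (not isolated), via cyclohexadienone 30 (not isolated)
Conditions: 8 (1.3 equiv), toluene, 80 °C then 110 °C, sealed tube; then K2CO3, MeOH, rt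
Reagents that add atoms: none
Why: Heating opens cyclobutenone 26 in a conrotatory 4π step, the aryloxy group turning outward, to vinylketene 27, whose C=C=O unit adds the electron-rich ynol ether 8 in a [2+2] cycloaddition to give vinylcyclobutenone 28, and a second 4π opening gives dienylketene 29. Ring B is then closed by thermal disrotatory 6π electrocyclisation of 29, which re-forms the C3–C4 bond between the ketene carbon and the aryloxy-bearing terminus, and cyclohexadienone 30 tautomerises to the phenol. This is the Danheiser benzannulation, known for cyclobutenones and alkoxy- or siloxyacetylenes giving resorcinol monoethers. The two new skeletal bonds are C2–C3 and C1–C6 of ring B, both made in the [2+2] step. The one selectivity needed is regiochemical: the nucleophilic terminal carbon of 8 must bond to the ketene carbonyl carbon, which the oxygen-induced polarisation of the ynol ether secures, so the ring A oxygen lands meta to the new hydroxyl and para to the ring C oxygen. No stereocentre is created, and the one in racemic 26 is lost on aromatisation.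

Step 13
Reactants: 31 3-(benzyloxy)-5-[2,4,6-tris(benzyloxy)phenoxy]-2-[3,4,5-tris(benzyloxy)-2-(methoxymethoxy)phenoxy]phenol
Product: 32 1,3-bis(benzyloxy)-5-[2,4,6-tris(benzyloxy)phenoxy]-2-[3,4,5-tris(benzyloxy)-2-(methoxymethoxy)phenoxy]benzene (rings A to C MOM ether)
Conditions: BnBr, K2CO3, DMF, rt to 50 °C
Reagents that add atoms: benzyl bromide BrCc1ccccc1
Why: Williamson benzylation should cap the only free hydroxyl of ring B before the copper chemistry.

Step 14
Reactants: 32 rings A to C MOM ether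
Product: 33 2,3,4-tris(benzyloxy)-6-{2,6-bis(benzyloxy)-4-[2,4,6-tris(benzyloxy)phenoxy]phenoxy}phenol (rings A to C phenol)
Conditions: conc. HCl (cat.), MeOH/THF, 45 °C
Reagents that add atoms: none
Why: Acid-catalysed acetal exchange with methanol should cleave the MOM ether alone, benzyl and diaryl ethers being inert, and so free the ring C hydroxyl at C2.

Step 15
Reactants: 34 1,3-bis(benzyloxy)benzene
Product: 37 2,6-bis(benzyloxy)phenol, via aryllithium 35 (not isolated), via dimethyl arylboronate 36 (not isolated)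
Conditions: n-BuLi, THF, 0 °C to rt; B(OMe)3, −78 °C to rt; AcOH, 30% H2O2, 0 °C
Reagents that add atoms: hydrogen peroxide OO
Why: Lithiation between the two benzyloxy groups, borylation and oxidation (directed ortho-metalation) should give the 2,6-dioxygenated phenol.

Step 16
Reactants: 37 2,6-bis(benzyloxy)phenol
Product: 38 2,6-bis(benzyloxy)-4-iodophenol
Conditions: I2, NaHCO3, THF/H2O, 0 °C to rt
Reagents that add atoms: iodine II
Why: Electrophilic aromatic iodination under mildly basic conditions should go para to the phenol oxygen, the strongest donor on the ring.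

Step 17
Reactants: 38 2,6-bis(benzyloxy)-4-iodophenol
Product: 39 1,2,3-tris(benzyloxy)-5-iodobenzene
Conditions: BnBr, K2CO3, DMF, rt
Reagents that add atoms: benzyl bromide BrCc1ccccc1
Why: Williamson benzylation of the phenol should give the ring K iodide.

Step 18
Reactants: 39 1,2,3-tris(benzyloxy)-5-iodobenzene
Product: 42 [3,4,5-tris(benzyloxy)phenyl]boronic acid, via aryllithium 40 (not isolated), via borate complex 41 (not isolated)
Conditions: n-BuLi, THF, −78 °C; B(Oi-Pr)3, −78 °C to rt; 1 M HCl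
Reagents that add atoms: triisopropyl borate CC(C)OB(OC(C)C)OC(C)C; water O
Why: Iodine–lithium exchange at low temperature, trapping with the borate and hydrolysis should give the boronic acid.

Step 19
Reactants: 38 2,6-bis(benzyloxy)-4-iodophenol; 42 [3,4,5-tris(benzyloxy)phenyl]boronic acid
Product: 43 1,3-bis(benzyloxy)-5-iodo-2-[3,4,5-tris(benzyloxy)phenoxy]benzene (rings J and K iodide)
Conditions: Cu(OAc)2 (1.5 equiv), pyridine, 4 Å MS, CH2Cl2, air, rt
Reagents that add atoms: none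
Why: Chan–Lam coupling mediated by divalent copper at room temperature should arylate the di-ortho-substituted phenol with the unhindered electron-rich boronic acid and leave the aryl iodide untouched.

Step 20
Reactants: 43 1,3-bis(benzyloxy)-5-iodo-2-[3,4,5-tris(benzyloxy)phenoxy]benzene
Product: 44 2,3,4-tris(benzyloxy)-6-[2,6-bis(benzyloxy)-4-iodophenoxy]benzaldehyde
Conditions: POCl3, DMF, 0 to 50 °C; then H2O
Reagents that add atoms: N,N-dimethylformamide CN(C)C=O; water O
Why: Vilsmeier–Haack formylation should occur only on the tris(benzyloxy)phenoxy ring, whose CH has three oxygen donors in ortho, ortho and para positions, while the iodinated ring has two donors and an ortho iodine.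

Step 21
Reactants: 44 2,3,4-tris(benzyloxy)-6-[2,6-bis(benzyloxy)-4-iodophenoxy]benzaldehyde
Product: 46 2,3,4-tris(benzyloxy)-6-[2,6-bis(benzyloxy)-4-iodophenoxy]phenol, via aryl formate 45 (not isolated)
Conditions: mCPBA, NaHCO3, CH2Cl2, 0 °C; then K2CO3 (cat.), MeOH/THF
Reagents that add atoms: mCPBA OOC(=O)c1cccc(Cl)c1
Why: Baeyer–Villiger oxidation of the aldehyde flanked by two oxygen substituents (Dakin-type) and methanolysis of formate 45 should give the phenol, the aryl iodide being inert to buffered peracid.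

Step 22
Reactants: 46 2,3,4-tris(benzyloxy)-6-[2,6-bis(benzyloxy)-4-iodophenoxy]phenol
Product: 47 1,3-bis(benzyloxy)-5-iodo-2-[3,4,5-tris(benzyloxy)-2-(methoxymethoxy)phenoxy]benzene (two-ring building block)
Conditions: NaH, MOMCl, THF/DMF, 0 °C
Reagents that add atoms: chloromethyl methyl ether COCCl
Why: O-Alkylation of the sodium phenoxide should cap the hindered hydroxyl and give a building block with one iodide and one masked phenol.

Step 23
Reactants: 33 rings A to C phenol; 47 two-ring building block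
Product: 48 rings A to E MOM ether (chain of rings A to E as in the target in which thirteen hydroxyls are benzyl ethers while the C2 oxygen of ring E carries MOM)
Conditions: CuI (cat.), picolinic acid, K3PO4, DMSO, 90 °C
Reagents that add atoms: none
Why: Ullmann-type diaryl ether synthesis should arylate the hindered ring C phenol with the aryl iodide, whose iodine sits between two ring hydrogens.

Step 24
Reactants: 48 rings A to E MOM ether
Product: 49 rings A to E phenol (the same chain bearing thirteen benzyl ethers plus a free hydroxyl at C2 of ring E)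
Conditions: conc. HCl (cat.), MeOH/THF, 45 °C
Reagents that add atoms: none
Why: Acid-catalysed MOM cleavage as in step 14 should free the ring E hydroxyl.

Step 25
Reactants: 49 rings A to E phenol; 47 two-ring building block
Product: 50 rings A to G MOM ether (chain of rings A to G as in the target in which eighteen hydroxyls are benzyl ethers while the C2 oxygen of ring G carries MOM)
Conditions: CuI (cat.), picolinic acid, K3PO4, DMSO, 90 °C
Reagents that add atoms: none
Why: The Ullmann-type coupling of step 23 is repeated on a phenol of the same local structure.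

Step 26
Reactants: 50 rings A to G MOM ether
Product: 51 rings A to G phenol (the same chain bearing eighteen benzyl ethers plus a free hydroxyl at C2 of ring G)
Conditions: conc. HCl (cat.), MeOH/THF, 45 °C
Reagents that add atoms: none
Why: Acid-catalysed MOM cleavage should free the ring G hydroxyl.

Step 27
Reactants: 51 rings A to G phenol; 47 two-ring building block
Product: 52 rings A to I MOM ether (chain of rings A to I as in the target in which twenty-three hydroxyls are benzyl ethers while the C2 oxygen of ring I carries MOM)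
Conditions: CuI (cat.), picolinic acid, K3PO4, DMSO, 90 °C
Reagents that add atoms: none
Why: The Ullmann-type coupling is repeated a third time on the same phenol type.

Step 28
Reactants: 52 rings A to I MOM ether
Product: 53 rings A to I phenol (the same chain bearing twenty-three benzyl ethers plus a free hydroxyl at C2 of ring I)
Conditions: conc. HCl (cat.), MeOH/THF, 45 °C
Reagents that add atoms: none
Why: Acid-catalysed MOM cleavage should free the ring I hydroxyl.

Step 29
Reactants: 53 rings A to I phenol; 43 rings J and K iodide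
Product: 54 octacosa-O-benzyl CNP0245174.0 (rings A to K in which all twenty-eight hydroxyls are benzyl ethers)
Conditions: CuI (cat.), picolinic acid, K3PO4, DMSO, 90 °C
Reagents that add atoms: none
Why: The same Ullmann-type coupling with the end-capped iodide 43 should complete the chain of 11 rings.

Step 30
Reactants: 54 octacosa-O-benzyl CNP0245174.0
Product: 55 CNP0245174.0
Conditions: H2, 10% Pd/C, THF/MeOH, rt, exclusion of air on work-up
Reagents that add atoms: none
Why: Hydrogenolysis of all 28 benzyl ethers should free the phenols without touching the diaryl ether bonds.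

Compound list
1 | 1,3,5-tris(benzyloxy)benzene | c1(OCc9ccccc9)cc(OCc9ccccc9)cc(OCc9ccccc9)c1 | starting material
2 | 2,4,6-tris(benzyloxy)phenyllithium | [Li]c1c(OCc9ccccc9)cc(OCc9ccccc9)cc1OCc9ccccc9 | intermediate
3 | dimethyl [2,4,6-tris(benzyloxy)phenyl]boronate | COB(OC)c1c(OCc9ccccc9)cc(OCc9ccccc9)cc1OCc9ccccc9 | intermediate
4 | 2,4,6-tris(benzyloxy)phenol | Oc1c(OCc9ccccc9)cc(OCc9ccccc9)cc1OCc9ccccc9 | intermediate
5 | 1,3,5-tris(benzyloxy)-2-{[(E)-1,2-dichloroethenyl]oxy}benzene | Cl/C=C(/Cl)Oc1c(OCc9ccccc9)cc(OCc9ccccc9)cc1OCc9ccccc9 | intermediate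
6 | 1,3,5-tris(benzyloxy)-2-[(chloroethynyl)oxy]benzene | ClC#COc1c(OCc9ccccc9)cc(OCc9ccccc9)cc1OCc9ccccc9 | intermediate
7 | lithium 2-[2,4,6-tris(benzyloxy)phenoxy]ethynide | [Li]C#COc1c(OCc9ccccc9)cc(OCc9ccccc9)cc1OCc9ccccc9 | intermediate
8 | 1,3,5-tris(benzyloxy)-2-(ethynyloxy)benzene | C#COc1c(OCc9ccccc9)cc(OCc9ccccc9)cc1OCc9ccccc9 | intermediate
9 | benzyl alcohol | OCc1ccccc1 | starting material
10 | benzyl (E)-1,2-dichloroethenyl ether | Cl/C=C(/Cl)OCc1ccccc1 | intermediate
11 | benzyl chloroethynyl ether | ClC#COCc1ccccc1 | intermediate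
12 | lithium 2-(benzyloxy)ethynide | [Li]C#COCc1ccccc1 | intermediate
13 | benzyl ethynyl ether | C#COCc1ccccc1 | intermediate
14 | 2,3,4-trihydroxybenzaldehyde | O=Cc1ccc(O)c(O)c1O | starting material
15 | 2,3,4-tris(benzyloxy)benzaldehyde | O=Cc1ccc(OCc9ccccc9)c(OCc9ccccc9)c1OCc9ccccc9 | intermediate
16 | 2,3,4-tris(benzyloxy)phenyl formate | O=COc1ccc(OCc9ccccc9)c(OCc9ccccc9)c1OCc9ccccc9 | intermediate
17 | 2,3,4-tris(benzyloxy)phenol | Oc1ccc(OCc9ccccc9)c(OCc9ccccc9)c1OCc9ccccc9 | intermediate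
18 | 1,2,3-tris(benzyloxy)-4-(methoxymethoxy)benzene | COCOc1ccc(OCc9ccccc9)c(OCc9ccccc9)c1OCc9ccccc9 | intermediate
19 | [3,4,5-tris(benzyloxy)-2-(methoxymethoxy)phenyl]lithium | COCOc1c([Li])cc(OCc9ccccc9)c(OCc9ccccc9)c1OCc9ccccc9 | intermediate
20 | dimethyl [3,4,5-tris(benzyloxy)-2-(methoxymethoxy)phenyl]boronate | COCOc1c(B(OC)OC)cc(OCc9ccccc9)c(OCc9ccccc9)c1OCc9ccccc9 | intermediate
21 | 3,4,5-tris(benzyloxy)-2-(methoxymethoxy)phenol | COCOc1c(O)cc(OCc9ccccc9)c(OCc9ccccc9)c1OCc9ccccc9 | intermediate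
22 | methyl 2-[3,4,5-tris(benzyloxy)-2-(methoxymethoxy)phenoxy]acetate | COCOc1c(OCC(=O)OC)cc(OCc9ccccc9)c(OCc9ccccc9)c1OCc9ccccc9 | intermediate
23 | 2-[3,4,5-tris(benzyloxy)-2-(methoxymethoxy)phenoxy]acetic acid | COCOc1c(OCC(O)=O)cc(OCc9ccccc9)c(OCc9ccccc9)c1OCc9ccccc9 | intermediate
24 | 2-[3,4,5-tris(benzyloxy)-2-(methoxymethoxy)phenoxy]acetyl chloride | COCOc1c(OCC(Cl)=O)cc(OCc9ccccc9)c(OCc9ccccc9)c1OCc9ccccc9 | intermediate
25 | [3,4,5-tris(benzyloxy)-2-(methoxymethoxy)phenoxy]ketene | COCOc1c(OC=C=O)cc(OCc9ccccc9)c(OCc9ccccc9)c1OCc9ccccc9 | intermediate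
26 | 3-(benzyloxy)-4-[3,4,5-tris(benzyloxy)-2-(methoxymethoxy)phenoxy]cyclobut-2-en-1-one (racemic) | O=C1C=C(OCc9ccccc9)C1Oc2cc(OCc9ccccc9)c(OCc9ccccc9)c(OCc9ccccc9)c2OCOC | intermediate
27 | (3Z)-3-(benzyloxy)-4-[3,4,5-tris(benzyloxy)-2-(methoxymethoxy)phenoxy]buta-1,3-dien-1-one (vinylketene) | O=C=C/C(OCc9ccccc9)=C/Oc2cc(OCc9ccccc9)c(OCc9ccccc9)c(OCc9ccccc9)c2OCOC | intermediate
28 | 4-[(Z)-1-(benzyloxy)-2-(ring C aryloxy)ethenyl]-3-[2,4,6-tris(benzyloxy)phenoxy]cyclobut-2-en-1-one (racemic vinylcyclobutenone) | O=C1C=C(Oc3c(OCc9ccccc9)cc(OCc9ccccc9)cc3OCc9ccccc9)C1/C(OCc9ccccc9)=C/Oc2cc(OCc9ccccc9)c(OCc9ccccc9)c(OCc9ccccc9)c2OCOC | intermediate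
29 | (3E,5Z)-5-(benzyloxy)-3-[2,4,6-tris(benzyloxy)phenoxy]-6-(ring C aryloxy)hexa-1,3,5-trien-1-one (dienylketene whose ketene carbon lies cis to the terminal vinyl group) | O=C=C/C(Oc3c(OCc9ccccc9)cc(OCc9ccccc9)cc3OCc9ccccc9)=C\C(OCc9ccccc9)=C\Oc2cc(OCc9ccccc9)c(OCc9ccccc9)c(OCc9ccccc9)c2OCOC | intermediate
30 | 5-(benzyloxy)-3-[2,4,6-tris(benzyloxy)phenoxy]-6-(ring C aryloxy)cyclohexa-2,4-dien-1-one (racemic) | O=C1C=C(Oc3c(OCc9ccccc9)cc(OCc9ccccc9)cc3OCc9ccccc9)C=C(OCc9ccccc9)C1Oc2cc(OCc9ccccc9)c(OCc9ccccc9)c(OCc9ccccc9)c2OCOC | intermediate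
31 | 3-(benzyloxy)-5-[2,4,6-tris(benzyloxy)phenoxy]-2-[3,4,5-tris(benzyloxy)-2-(methoxymethoxy)phenoxy]phenol | Oc1cc(Oc3c(OCc9ccccc9)cc(OCc9ccccc9)cc3OCc9ccccc9)cc(OCc9ccccc9)c1Oc2cc(OCc9ccccc9)c(OCc9ccccc9)c(OCc9ccccc9)c2OCOC | intermediate
32 | 1,3-bis(benzyloxy)-5-[2,4,6-tris(benzyloxy)phenoxy]-2-[3,4,5-tris(benzyloxy)-2-(methoxymethoxy)phenoxy]benzene (rings A to C MOM ether) | c9ccccc9COc1cc(OCc9ccccc9)c(Oc2cc(OCc9ccccc9)c(Oc3cc(OCc9ccccc9)c(OCc9ccccc9)c(OCc9ccccc9)c3OCOC)c(OCc9ccccc9)c2)c(OCc9ccccc9)c1 | intermediate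
33 | 2,3,4-tris(benzyloxy)-6-{2,6-bis(benzyloxy)-4-[2,4,6-tris(benzyloxy)phenoxy]phenoxy}phenol (rings A to C phenol) | c9ccccc9COc1cc(OCc9ccccc9)c(Oc2cc(OCc9ccccc9)c(Oc3cc(OCc9ccccc9)c(OCc9ccccc9)c(OCc9ccccc9)c3O)c(OCc9ccccc9)c2)c(OCc9ccccc9)c1 | intermediate
34 | 1,3-bis(benzyloxy)benzene | c1cc(OCc9ccccc9)cc(OCc9ccccc9)c1 | starting material
35 | 2,6-bis(benzyloxy)phenyllithium | [Li]c1c(OCc9ccccc9)cccc1OCc9ccccc9 | intermediate
36 | dimethyl [2,6-bis(benzyloxy)phenyl]boronate | COB(OC)c1c(OCc9ccccc9)cccc1OCc9ccccc9 | intermediate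
37 | 2,6-bis(benzyloxy)phenol | Oc1c(OCc9ccccc9)cccc1OCc9ccccc9 | intermediate
38 | 2,6-bis(benzyloxy)-4-iodophenol | Oc1c(OCc9ccccc9)cc(I)cc1OCc9ccccc9 | intermediate
39 | 1,2,3-tris(benzyloxy)-5-iodobenzene | Ic1cc(OCc9ccccc9)c(OCc9ccccc9)c(OCc9ccccc9)c1 | intermediate
40 | 3,4,5-tris(benzyloxy)phenyllithium | [Li]c1cc(OCc9ccccc9)c(OCc9ccccc9)c(OCc9ccccc9)c1 | intermediate
41 | lithium triisopropoxy[3,4,5-tris(benzyloxy)phenyl]borate | [Li+].CC(C)O[B-](OC(C)C)(OC(C)C)c1cc(OCc9ccccc9)c(OCc9ccccc9)c(OCc9ccccc9)c1 | intermediate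
42 | [3,4,5-tris(benzyloxy)phenyl]boronic acid | OB(O)c1cc(OCc9ccccc9)c(OCc9ccccc9)c(OCc9ccccc9)c1 | intermediate
43 | 1,3-bis(benzyloxy)-5-iodo-2-[3,4,5-tris(benzyloxy)phenoxy]benzene (rings J and K iodide) | Ic1cc(OCc9ccccc9)c(Oc2cc(OCc9ccccc9)c(OCc9ccccc9)c(OCc9ccccc9)c2)c(OCc9ccccc9)c1 | intermediate
44 | 2,3,4-tris(benzyloxy)-6-[2,6-bis(benzyloxy)-4-iodophenoxy]benzaldehyde | Ic1cc(OCc9ccccc9)c(Oc2cc(OCc9ccccc9)c(OCc9ccccc9)c(OCc9ccccc9)c2C=O)c(OCc9ccccc9)c1 | intermediate
45 | 2,3,4-tris(benzyloxy)-6-[2,6-bis(benzyloxy)-4-iodophenoxy]phenyl formate | Ic1cc(OCc9ccccc9)c(Oc2cc(OCc9ccccc9)c(OCc9ccccc9)c(OCc9ccccc9)c2OC=O)c(OCc9ccccc9)c1 | intermediate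
46 | 2,3,4-tris(benzyloxy)-6-[2,6-bis(benzyloxy)-4-iodophenoxy]phenol | Ic1cc(OCc9ccccc9)c(Oc2cc(OCc9ccccc9)c(OCc9ccccc9)c(OCc9ccccc9)c2O)c(OCc9ccccc9)c1 | intermediate
47 | 1,3-bis(benzyloxy)-5-iodo-2-[3,4,5-tris(benzyloxy)-2-(methoxymethoxy)phenoxy]benzene (two-ring building block) | Ic1cc(OCc9ccccc9)c(Oc2cc(OCc9ccccc9)c(OCc9ccccc9)c(OCc9ccccc9)c2OCOC)c(OCc9ccccc9)c1 | intermediate
48 | rings A to E MOM ether (chain of rings A to E as in the target in which thirteen hydroxyls are benzyl ethers while the C2 oxygen of ring E carries MOM) | c9ccccc9COc1cc(OCc9ccccc9)c(Oc2cc(OCc9ccccc9)c(Oc3cc(OCc9ccccc9)c(OCc9ccccc9)c(OCc9ccccc9)c3Oc3cc(OCc9ccccc9)c(Oc4cc(OCc9ccccc9)c(OCc9ccccc9)c(OCc9ccccc9)c4OCOC)c(OCc9ccccc9)c3)c(OCc9ccccc9)c2)c(OCc9ccccc9)c1 | intermediate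
49 | rings A to E phenol (the same chain bearing thirteen benzyl ethers plus a free hydroxyl at C2 of ring E) | c9ccccc9COc1cc(OCc9ccccc9)c(Oc2cc(OCc9ccccc9)c(Oc3cc(OCc9ccccc9)c(OCc9ccccc9)c(OCc9ccccc9)c3Oc3cc(OCc9ccccc9)c(Oc4cc(OCc9ccccc9)c(OCc9ccccc9)c(OCc9ccccc9)c4O)c(OCc9ccccc9)c3)c(OCc9ccccc9)c2)c(OCc9ccccc9)c1 | intermediate
50 | rings A to G MOM ether (chain of rings A to G as in the target in which eighteen hydroxyls are benzyl ethers while the C2 oxygen of ring G carries MOM) | c9ccccc9COc1cc(OCc9ccccc9)c(Oc2cc(OCc9ccccc9)c(Oc3cc(OCc9ccccc9)c(OCc9ccccc9)c(OCc9ccccc9)c3Oc3cc(OCc9ccccc9)c(Oc4cc(OCc9ccccc9)c(OCc9ccccc9)c(OCc9ccccc9)c4Oc4cc(OCc9ccccc9)c(Oc5cc(OCc9ccccc9)c(OCc9ccccc9)c(OCc9ccccc9)c5OCOC)c(OCc9ccccc9)c4)c(OCc9ccccc9)c3)c(OCc9ccccc9)c2)c(OCc9ccccc9)c1 | intermediate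
51 | rings A to G phenol (the same chain bearing eighteen benzyl ethers plus a free hydroxyl at C2 of ring G) | c9ccccc9COc1cc(OCc9ccccc9)c(Oc2cc(OCc9ccccc9)c(Oc3cc(OCc9ccccc9)c(OCc9ccccc9)c(OCc9ccccc9)c3Oc3cc(OCc9ccccc9)c(Oc4cc(OCc9ccccc9)c(OCc9ccccc9)c(OCc9ccccc9)c4Oc4cc(OCc9ccccc9)c(Oc5cc(OCc9ccccc9)c(OCc9ccccc9)c(OCc9ccccc9)c5O)c(OCc9ccccc9)c4)c(OCc9ccccc9)c3)c(OCc9ccccc9)c2)c(OCc9ccccc9)c1 | intermediate
52 | rings A to I MOM ether (chain of rings A to I as in the target in which twenty-three hydroxyls are benzyl ethers while the C2 oxygen of ring I carries MOM) | c9ccccc9COc1cc(OCc9ccccc9)c(Oc2cc(OCc9ccccc9)c(Oc3cc(OCc9ccccc9)c(OCc9ccccc9)c(OCc9ccccc9)c3Oc3cc(OCc9ccccc9)c(Oc4cc(OCc9ccccc9)c(OCc9ccccc9)c(OCc9ccccc9)c4Oc4cc(OCc9ccccc9)c(Oc5cc(OCc9ccccc9)c(OCc9ccccc9)c(OCc9ccccc9)c5Oc5cc(OCc9ccccc9)c(Oc6cc(OCc9ccccc9)c(OCc9ccccc9)c(OCc9ccccc9)c6OCOC)c(OCc9ccccc9)c5)c(OCc9ccccc9)c4)c(OCc9ccccc9)c3)c(OCc9ccccc9)c2)c(OCc9ccccc9)c1 | intermediate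
53 | rings A to I phenol (the same chain bearing twenty-three benzyl ethers plus a free hydroxyl at C2 of ring I) | c9ccccc9COc1cc(OCc9ccccc9)c(Oc2cc(OCc9ccccc9)c(Oc3cc(OCc9ccccc9)c(OCc9ccccc9)c(OCc9ccccc9)c3Oc3cc(OCc9ccccc9)c(Oc4cc(OCc9ccccc9)c(OCc9ccccc9)c(OCc9ccccc9)c4Oc4cc(OCc9ccccc9)c(Oc5cc(OCc9ccccc9)c(OCc9ccccc9)c(OCc9ccccc9)c5Oc5cc(OCc9ccccc9)c(Oc6cc(OCc9ccccc9)c(OCc9ccccc9)c(OCc9ccccc9)c6O)c(OCc9ccccc9)c5)c(OCc9ccccc9)c4)c(OCc9ccccc9)c3)c(OCc9ccccc9)c2)c(OCc9ccccc9)c1 | intermediate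
54 | octacosa-O-benzyl CNP0245174.0 (rings A to K in which all twenty-eight hydroxyls are benzyl ethers) | c9ccccc9COc1cc(OCc9ccccc9)c(Oc2cc(OCc9ccccc9)c(Oc3cc(OCc9ccccc9)c(OCc9ccccc9)c(OCc9ccccc9)c3Oc3cc(OCc9ccccc9)c(Oc4cc(OCc9ccccc9)c(OCc9ccccc9)c(OCc9ccccc9)c4Oc4cc(OCc9ccccc9)c(Oc5cc(OCc9ccccc9)c(OCc9ccccc9)c(OCc9ccccc9)c5Oc5cc(OCc9ccccc9)c(Oc6cc(OCc9ccccc9)c(OCc9ccccc9)c(OCc9ccccc9)c6Oc6cc(OCc9ccccc9)c(Oc7cc(OCc9ccccc9)c(OCc9ccccc9)c(OCc9ccccc9)c7)c(OCc9ccccc9)c6)c(OCc9ccccc9)c5)c(OCc9ccccc9)c4)c(OCc9ccccc9)c3)c(OCc9ccccc9)c2)c(OCc9ccccc9)c1 | intermediate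
55 | CNP0245174.0 | Oc1cc(O)c(Oc2cc(O)c(Oc3cc(O)c(O)c(O)c3Oc3cc(O)c(Oc4cc(O)c(O)c(O)c4Oc4cc(O)c(Oc5cc(O)c(O)c(O)c5Oc5cc(O)c(Oc6cc(O)c(O)c(O)c6Oc6cc(O)c(Oc7cc(O)c(O)c(O)c7)c(O)c6)c(O)c5)c(O)c4)c(O)c3)c(O)c2)c(O)c1 | target

Total step count: 30. Longest linear sequence: 17 steps (from 14 through steps 6 to 14 and 23 to 30).

Steps most likely to fail

Step 12. The ynol ether may polymerise, or the vinylketene may dimerise or acylate the product phenol, faster than the cycloaddition and electrocyclisation cascade runs. Fallback: ring B is brought in as an aryl iodide instead of being built. Phenol 4 and iodide 47 are joined by the Ullmann-type coupling used in step 23 (CuI, picolinic acid, K3PO4, DMSO, 90 °C), the hindered partner being the phenol and the iodide carbon lying between two ring hydrogens. This sets out from 4 and 47 and returns to the route at 32 without any new compound.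

Step 11. The benzyl ynol ether may rearrange sigmatropically before it is trapped, or the aryloxyketene may dimerise. Fallback: setting out from acid 23, acid chloride 24 and ketene 25 are made as before and the ketene is trapped with commercial ethoxyacetylene, which has no rearrangement pathway at room temperature, to give 3-ethoxy-4-[3,4,5-tris(benzyloxy)-2-(methoxymethoxy)phenoxy]cyclobut-2-en-1-one F1. Acid-catalysed vinylogous transetherification of F1 with benzyl alcohol (cat. pyridinium p-toluenesulfonate, toluene, rt, ethanol removed under reduced pressure) then exchanges ethoxy for benzyloxy and returns to the route at 26. The MOM ether is the group to watch in the exchange.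

Step 23 (the same concern holds for steps 25, 27 and 29). Ligand exchange at copper may be slow with the crowded phenoxide, so that the iodide is reduced or conversion stalls. Fallback: setting out from iodide 47, iodine–lithium exchange (n-BuLi, THF, −78 °C) gives {3,5-bis(benzyloxy)-4-[3,4,5-tris(benzyloxy)-2-(methoxymethoxy)phenoxy]phenyl}lithium F2, B(Oi-Pr)3 gives the lithium triisopropoxy(aryl)borate F3, and brief hydrolysis with cold dilute HCl gives {3,5-bis(benzyloxy)-4-[3,4,5-tris(benzyloxy)-2-(methoxymethoxy)phenoxy]phenyl}boronic acid F4. Chan–Lam coupling of F4 with phenol 33 under the conditions of step 19 (Cu(OAc)2, pyridine, 4 Å MS, CH2Cl2, air, rt) returns to the route at 48; F4 serves steps 25 and 27 in the same way.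

Further compounds
F0 | step 12 | none | none
F1 | step 11 | 3-ethoxy-4-[3,4,5-tris(benzyloxy)-2-(methoxymethoxy)phenoxy]cyclobut-2-en-1-one (racemic) | O=C1C=C(OCC)C1Oc2cc(OCc9ccccc9)c(OCc9ccccc9)c(OCc9ccccc9)c2OCOC
F2 | step 23 | {3,5-bis(benzyloxy)-4-[3,4,5-tris(benzyloxy)-2-(methoxymethoxy)phenoxy]phenyl}lithium | [Li]c1cc(OCc9ccccc9)c(Oc2cc(OCc9ccccc9)c(OCc9ccccc9)c(OCc9ccccc9)c2OCOC)c(OCc9ccccc9)c1
F3 | step 23 | lithium triisopropoxy{3,5-bis(benzyloxy)-4-[3,4,5-tris(benzyloxy)-2-(methoxymethoxy)phenoxy]phenyl}borate | [Li+].CC(C)O[B-](OC(C)C)(OC(C)C)c1cc(OCc9ccccc9)c(Oc2cc(OCc9ccccc9)c(OCc9ccccc9)c(OCc9ccccc9)c2OCOC)c(OCc9ccccc9)c1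
F4 | step 23 | {3,5-bis(benzyloxy)-4-[3,4,5-tris(benzyloxy)-2-(methoxymethoxy)phenoxy]phenyl}boronic acid | OB(O)c1cc(OCc9ccccc9)c(Oc2cc(OCc9ccccc9)c(OCc9ccccc9)c(OCc9ccccc9)c2OCOC)c(OCc9ccccc9)c1
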